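The three oxygens of ring A are all different (O1 of ring C on C8a, a methyl ether on C5, a free hydroxyl on C7) and the aldehyde sits on C8, so ring A is built, not carved out of a symmetric phloroglucinol. It is disconnected at C4a–C8a, C5–C6 and C8–C8a into a silyl ynol ether that already carries C2–C4, the C3 stereocentre and ring B, and a 3-(4-methoxybenzyloxy)cyclobutenone. One thermal pericyclic cascade should deliver the benzene ring with each oxygen capped differently and only the C8a phenol free; this phenol then steers formylation to C8 and closes ring C. C3 is set earlier by rhodium-catalysed asymmetric arylation.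

Key step: step 8

Remarks on the chemistry
- Isoflavan numbering is used (O1, C2, C3, C4, C4a, C5–C8, C8a; ring B primed). The target is the (3R) enantiomer, and the CH2–CH(aryl)–CH2O unit keeps the same spatial arrangement and the descriptor R in every intermediate from 9 onward.
- ArB = 2,4-bis(methoxymethoxy)-3-(3-methylbut-2-en-1-yl)phenyl (protected ring B). MOM = methoxymethyl, PMB = 4-methoxybenzyl, TBS = tert-butyldimethylsilyl, TIPS = triisopropylsilyl, BINAP = 2,2′-bis(diphenylphosphino)-1,1′-binaphthyl.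
- Assumption: (S)-BINAP delivers the aryl group to the α-si face of the (E)-enoate, as in the accepted model for this ligand, which gives the (R) ester. If the sense proved opposite, (R)-BINAP would be used.
- The silyloxy ester 9 is made directly by arylation of an acyclic 4-silyloxy enoate, so no lactone has to be opened and reprotected.

Step 1
Reactants: 1 resorcinol
Product: 2 1,3-bis(methoxymethoxy)benzene
Conditions: NaH, MOMCl, DMF, 0 °C → rt
Reagents that add atoms: chloromethyl methyl ether, COCCl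
Why: Williamson-type O-alkylation of both phenoxides gives the bis-acetal, which serves as the directing group for the two metalations that follow.

Step 2
Reactants: 2 1,3-bis(methoxymethoxy)benzene; 3 prenyl bromide
Product: 4 1,3-bis(methoxymethoxy)-2-(3-methylbut-2-en-1-yl)benzene
Conditions: n-BuLi, THF, 0 °C; CuI (10 mol %), then 3, −78 °C → rt
Reagents that add atoms: none
Why: Directed ortho-metalation removes the proton between the two MOM ethers, and the aryl metal species is alkylated at the primary carbon of the allylic bromide, CuI suppressing SN2′ attack.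

Step 3
Reactants: 4 1,3-bis(methoxymethoxy)-2-(3-methylbut-2-en-1-yl)benzene
Product: 5 [2,4-bis(methoxymethoxy)-3-(3-methylbut-2-en-1-yl)phenyl]boronic acid
Conditions: s-BuLi, TMEDA, THF, −78 °C; B(OiPr)3, −78 °C → rt; H2O (NH4Cl buffer, pH 6)
Reagents that add atoms: triisopropyl borate, CC(C)OB(OC(C)C)OC(C)C; water, O
Why: A second directed ortho-metalation under kinetic control at −78 °C takes the only remaining position ortho to a MOM ether in preference to the benzylic-allylic CH2, and borate trapping followed by hydrolysis gives the boronic acid.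

Step 4
Reactants: 6 [(tert-butyldimethylsilyl)oxy]acetaldehyde; 7 ethyl (triphenylphosphoranylidene)acetate
Product: 8 ethyl (2E)-4-[(tert-butyldimethylsilyl)oxy]but-2-enoate
Conditions: CH2Cl2, rt
Reagents that add atoms: none
Why: Wittig olefination with a stabilised ylide gives the (E)-enoate selectively.

Step 5
Reactants: 8 ethyl (2E)-4-[(tert-butyldimethylsilyl)oxy]but-2-enoate; 5 [2,4-bis(methoxymethoxy)-3-(3-methylbut-2-en-1-yl)phenyl]boronic acid (2 equivalents)
Product: 9 ethyl (3R)-3-ArB-4-[(tert-butyldimethylsilyl)oxy]butanoate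
Conditions: [Rh(OH)((S)-BINAP)]2 (1.5 mol %), 1,4-dioxane/H2O (10:1), 60 °C
Reagents that add atoms: none
Why: In this Hayashi–Miyaura asymmetric 1,4-addition the aryl–rhodium species bound to (S)-BINAP inserts the (E)-enoate from its α-si face, which sets C3 as R, and the hydroxo-rhodium precatalyst allows a moderate temperature that limits protodeboronation of the ortho-alkoxy boronic acid.

Step 6
Reactants: 9 ethyl (3R)-3-ArB-4-[(tert-butyldimethylsilyl)oxy]butanoate
Product: 12 triisopropyl({(4R)-4-ArB-5-[(tert-butyldimethylsilyl)oxy]pent-1-yn-1-yl}oxy)silane, via lithium dibromoenolate 10 (not isolated), via lithium ynolate 11 (not isolated)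
Conditions: CH2Br2, lithium 2,2,6,6-tetramethylpiperidide, THF, −78 °C; 9; LiN(SiMe3)2; n-BuLi, −78 → 0 °C; i-Pr3SiCl, −78 °C → rt
Reagents that add atoms: dibromomethane, BrCBr; chlorotriisopropylsilane, CC(C)[Si](Cl)(C(C)C)C(C)C
Why: This is the Kowalski ester homologation stopped at the ynolate, in which LiCHBr2 adds to the ester, bromine–lithium exchange on enolate 10 triggers a 1,2-shift of the alkyl group to give ynolate 11, and the bulky silyl chloride traps it on oxygen, while C3 is β to the carbonyl and is not touched.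

Step 7
Reactants: 13 3-ethoxycyclobut-2-en-1-one; 14 4-methoxybenzyl alcohol
Product: 15 3-[(4-methoxybenzyl)oxy]cyclobut-2-en-1-one
Conditions: PPTS (10 mol %), toluene, 45 °C, reduced pressure (EtOH removed)
Reagents that add atoms: none
Why: Acid-catalysed alcohol exchange of a vinylogous ester proceeds by addition–elimination at the alkoxy-bearing carbon and is driven by removal of ethanol.

Step 8
Reactants: 12 triisopropyl({(4R)-4-ArB-5-[(tert-butyldimethylsilyl)oxy]pent-1-yn-1-yl}oxy)silane; 15 3-[(4-methoxybenzyl)oxy]cyclobut-2-en-1-one (1.5 equivalents)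
Product: 20 2-{(2R)-2-ArB-3-[(tert-butyldimethylsilyl)oxy]propyl}-5-[(4-methoxybenzyl)oxy]-3-[(triisopropylsilyl)oxy]phenol, via vinylketene 16 (not isolated), via vinylcyclobutenone 17 (not isolated), via dienylketene 18 (not isolated), via cyclohexadienone 19 (not isolated)
Conditions: toluene (degassed), 80 °C then 110 °C, sealed tube
Reagents that add atoms: none
Why: Proposed new method: the closest known reaction is the Danheiser benzannulation of 3-alkyl- and 3-aryl-cyclobutenones with silyl ynol ethers, and the new element is the alkoxy group on the enone β-carbon of the cyclobutenone, which should still allow thermal 4π electrocyclic opening to (2-alkoxyvinyl)ketene 16 because relief of ring strain drives that step. Ketene 16 adds to the electron-rich triple bond of 12 by [2+2] cycloaddition, its electrophilic carbonyl carbon bonding to the nucleophilic alkyl-bearing carbon of the ynol ether (C8a–C4a) and its α-carbon to the silyloxy carbon (C6–C5), to give 17. A second 4π opening gives dienylketene 18, and ring A is closed by thermal 6π electrocyclisation (C8–C8a) to dienone 19, which tautomerises irreversibly to phenol 20. No stereocentre is formed, and C3 lies outside the reacting π system and keeps its configuration. The one selectivity required, the orientation of the [2+2] step that places the side chain on C4a between the new phenol and the silyloxy carbon, is secured by the polarisation of the silyloxyalkyne. The MOM, TBS and PMB ethers and the prenyl alkene are inert to these neutral thermal conditions, and a small excess of 15 makes up for ketene lost to dimerisation.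

Step 9
Reactants: 20 2-{(2R)-2-ArB-3-[(tert-butyldimethylsilyl)oxy]propyl}-5-[(4-methoxybenzyl)oxy]-3-[(triisopropylsilyl)oxy]phenol
Product: 21 3-{(2R)-2-ArB-3-[(tert-butyldimethylsilyl)oxy]propyl}-2-hydroxy-6-[(4-methoxybenzyl)oxy]-4-[(triisopropylsilyl)oxy]benzaldehyde
Conditions: MgCl2, Et3N, (CH2O)n, THF, 65 °C; aq. NH4Cl
Reagents that add atoms: paraformaldehyde (formaldehyde), C=O
Why: In the Casnati–Skattebøl ortho-formylation the magnesium phenoxide delivers formaldehyde to its ortho position and a second formaldehyde oxidises the benzylic alkoxide, and since C8 is the only free position ortho to the C8a phenol the para position C6 is left alone.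

Step 10
Reactants: 21 3-{(2R)-2-ArB-3-[(tert-butyldimethylsilyl)oxy]propyl}-2-hydroxy-6-[(4-methoxybenzyl)oxy]-4-[(triisopropylsilyl)oxy]benzaldehyde
Product: 22 3-[(2R)-2-ArB-3-hydroxypropyl]-2-hydroxy-6-[(4-methoxybenzyl)oxy]-4-[(triisopropylsilyl)oxy]benzaldehyde
Conditions: AcOH/THF/H2O (3:1:1), rt
Reagents that add atoms: none
Why: Mild acid hydrolysis cleaves the primary alkyl TBS ether much faster than the hindered aryl TIPS ether, the aryl MOM acetals or the PMB ether.

Step 11
Reactants: 22 3-[(2R)-2-ArB-3-hydroxypropyl]-2-hydroxy-6-[(4-methoxybenzyl)oxy]-4-[(triisopropylsilyl)oxy]benzaldehyde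
Product: 23 (3R)-3-ArB-7-[(4-methoxybenzyl)oxy]-5-[(triisopropylsilyl)oxy]-3,4-dihydro-2H-chromene-8-carbaldehyde
Conditions: PPh3, DIAD, THF (0.02 M), 0 °C → rt
Reagents that add atoms: none
Why: In this intramolecular Mitsunobu etherification the acidic, formyl-flanked C8a phenol displaces the activated primary C2 alcohol in a 6-exo-tet closure of ring C, and C3 is not a reacting centre and keeps its configuration.

Step 12
Reactants: 23 (3R)-3-ArB-7-[(4-methoxybenzyl)oxy]-5-[(triisopropylsilyl)oxy]-3,4-dihydro-2H-chromene-8-carbaldehyde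
Product: 25 (3R)-3-ArB-5-methoxy-7-[(4-methoxybenzyl)oxy]-3,4-dihydro-2H-chromene-8-carbaldehyde, via caesium phenoxide 24 (not isolated)
Conditions: CsF, MeI, DMF, rt
Reagents that add atoms: iodomethane, CI
Why: Fluoride cleaves the aryl TIPS ether, which the para formyl group activates as a vinylogous silyl ester, and the caesium phenoxide is O-methylated in the same flask (Williamson ether synthesis).

Step 13
Reactants: 25 (3R)-3-ArB-5-methoxy-7-[(4-methoxybenzyl)oxy]-3,4-dihydro-2H-chromene-8-carbaldehyde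
Product: 26 (3R)-3-[2,4-dihydroxy-3-(3-methylbut-2-en-1-yl)phenyl]-7-hydroxy-5-methoxy-3,4-dihydro-2H-chromene-8-carbaldehyde
Conditions: 3 M aq. HCl/MeOH (1:4), 40 °C
Reagents that add atoms: none
Why: Acid-catalysed solvolysis removes the two MOM acetals and the PMB ether, whose cation is trapped by methanol, at a moderate temperature of the kind commonly used to unmask C-prenyl resorcinols without addition of the phenol to the alkene.

Compound list
1 | resorcinol (benzene-1,3-diol) | Oc1cccc(O)c1 | starting material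
2 | 1,3-bis(methoxymethoxy)benzene | COCOc1cccc(OCOC)c1 | intermediate
3 | prenyl bromide (1-bromo-3-methylbut-2-ene) | CC(C)=CCBr | starting material
4 | 1,3-bis(methoxymethoxy)-2-(3-methylbut-2-en-1-yl)benzene | COCOc1cccc(OCOC)c1CC=C(C)C | intermediate
5 | [2,4-bis(methoxymethoxy)-3-(3-methylbut-2-en-1-yl)phenyl]boronic acid | COCOc1ccc(B(O)O)c(OCOC)c1CC=C(C)C | intermediate
6 | [(tert-butyldimethylsilyl)oxy]acetaldehyde | O=CCO[Si](C)(C)C(C)(C)C | starting material
7 | ethyl (triphenylphosphoranylidene)acetate | CCOC(=O)C=P(c1ccccc1)(c1ccccc1)c1ccccc1 | starting material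
8 | ethyl (2E)-4-[(tert-butyldimethylsilyl)oxy]but-2-enoate | CCOC(=O)/C=C/CO[Si](C)(C)C(C)(C)C | intermediate
9 | ethyl (3R)-3-[2,4-bis(methoxymethoxy)-3-(3-methylbut-2-en-1-yl)phenyl]-4-[(tert-butyldimethylsilyl)oxy]butanoate | CCOC(=O)C[C@H](c1ccc(OCOC)c(CC=C(C)C)c1OCOC)CO[Si](C)(C)C(C)(C)C | intermediate
10 | lithium (4R)-1,1-dibromo-4-ArB-5-[(tert-butyldimethylsilyl)oxy]pent-1-en-2-olate | [Li+].[O-]C(C[C@H](c1ccc(OCOC)c(CC=C(C)C)c1OCOC)CO[Si](C)(C)C(C)(C)C)=C(Br)Br | intermediate
11 | lithium (4R)-4-ArB-5-[(tert-butyldimethylsilyl)oxy]pent-1-yn-1-olate | [Li+].[O-]C#CC[C@H](c1ccc(OCOC)c(CC=C(C)C)c1OCOC)CO[Si](C)(C)C(C)(C)C | intermediate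
12 | triisopropyl({(4R)-4-[2,4-bis(methoxymethoxy)-3-(3-methylbut-2-en-1-yl)phenyl]-5-[(tert-butyldimethylsilyl)oxy]pent-1-yn-1-yl}oxy)silane | CC(C)[Si](OC#CC[C@H](c1ccc(OCOC)c(CC=C(C)C)c1OCOC)CO[Si](C)(C)C(C)(C)C)(C(C)C)C(C)C | intermediate
13 | 3-ethoxycyclobut-2-en-1-one | CCOC1=CC(=O)C1 | starting material
14 | 4-methoxybenzyl alcohol | COc1ccc(CO)cc1 | starting material
15 | 3-[(4-methoxybenzyl)oxy]cyclobut-2-en-1-one | O=C1CC(OCc2ccc(OC)cc2)=C1 | intermediate
16 | 3-[(4-methoxybenzyl)oxy]buta-1,3-dien-1-one (vinylketene) | C=C(OCc1ccc(OC)cc1)C=C=O | intermediate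
17 | 2-{(2R)-2-ArB-3-[(tert-butyldimethylsilyl)oxy]propyl}-4-{1-[(4-methoxybenzyl)oxy]ethenyl}-3-[(triisopropylsilyl)oxy]cyclobut-2-en-1-one (both epimers at the ring CH) | O=C1C(C[C@H](c2ccc(OCOC)c(CC=C(C)C)c2OCOC)CO[Si](C)(C)C(C)(C)C)=C(O[Si](C(C)C)(C(C)C)C(C)C)C1C(=C)OCc1ccc(OC)cc1 | intermediate
18 | (3E)-2-{(2R)-2-ArB-3-[(tert-butyldimethylsilyl)oxy]propyl}-5-[(4-methoxybenzyl)oxy]-3-[(triisopropylsilyl)oxy]hexa-1,3,5-trien-1-one (ketene carbon chain and alkoxyvinyl group cis) | O=C=C(C[C@H](c1ccc(OCOC)c(CC=C(C)C)c1OCOC)CO[Si](C)(C)C(C)(C)C)/C(O[Si](C(C)C)(C(C)C)C(C)C)=C\C(=C)OCc1ccc(OC)cc1 | intermediate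
19 | 2-{(2R)-2-ArB-3-[(tert-butyldimethylsilyl)oxy]propyl}-5-[(4-methoxybenzyl)oxy]-3-[(triisopropylsilyl)oxy]cyclohexa-2,4-dien-1-one | O=C1CC(OCc2ccc(OC)cc2)=CC(O[Si](C(C)C)(C(C)C)C(C)C)=C1C[C@H](c1ccc(OCOC)c(CC=C(C)C)c1OCOC)CO[Si](C)(C)C(C)(C)C | intermediate
20 | 2-{(2R)-2-ArB-3-[(tert-butyldimethylsilyl)oxy]propyl}-5-[(4-methoxybenzyl)oxy]-3-[(triisopropylsilyl)oxy]phenol | Oc1cc(OCc2ccc(OC)cc2)cc(O[Si](C(C)C)(C(C)C)C(C)C)c1C[C@H](c1ccc(OCOC)c(CC=C(C)C)c1OCOC)CO[Si](C)(C)C(C)(C)C | intermediate
21 | 3-{(2R)-2-ArB-3-[(tert-butyldimethylsilyl)oxy]propyl}-2-hydroxy-6-[(4-methoxybenzyl)oxy]-4-[(triisopropylsilyl)oxy]benzaldehyde | Oc1c(C=O)c(OCc2ccc(OC)cc2)cc(O[Si](C(C)C)(C(C)C)C(C)C)c1C[C@H](c1ccc(OCOC)c(CC=C(C)C)c1OCOC)CO[Si](C)(C)C(C)(C)C | intermediate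
22 | 3-[(2R)-2-ArB-3-hydroxypropyl]-2-hydroxy-6-[(4-methoxybenzyl)oxy]-4-[(triisopropylsilyl)oxy]benzaldehyde | Oc1c(C=O)c(OCc2ccc(OC)cc2)cc(O[Si](C(C)C)(C(C)C)C(C)C)c1C[C@H](c1ccc(OCOC)c(CC=C(C)C)c1OCOC)CO | intermediate
23 | (3R)-3-ArB-7-[(4-methoxybenzyl)oxy]-5-[(triisopropylsilyl)oxy]-3,4-dihydro-2H-chromene-8-carbaldehyde | CC(C)[Si](Oc1cc(OCc3ccc(OC)cc3)c(C=O)c2c1C[C@H](c1ccc(OCOC)c(CC=C(C)C)c1OCOC)CO2)(C(C)C)C(C)C | intermediate
24 | caesium (3R)-3-ArB-8-formyl-7-[(4-methoxybenzyl)oxy]-3,4-dihydro-2H-chromen-5-olate | [Cs+].[O-]c1cc(OCc3ccc(OC)cc3)c(C=O)c2c1C[C@H](c1ccc(OCOC)c(CC=C(C)C)c1OCOC)CO2 | intermediate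
25 | (3R)-3-[2,4-bis(methoxymethoxy)-3-(3-methylbut-2-en-1-yl)phenyl]-5-methoxy-7-[(4-methoxybenzyl)oxy]-3,4-dihydro-2H-chromene-8-carbaldehyde | COc1cc(OCc3ccc(OC)cc3)c(C=O)c2c1C[C@H](c1ccc(OCOC)c(CC=C(C)C)c1OCOC)CO2 | intermediate
26 | (3R)-3-[2,4-dihydroxy-3-(3-methylbut-2-en-1-yl)phenyl]-7-hydroxy-5-methoxy-3,4-dihydro-2H-chromene-8-carbaldehyde | COc1cc(O)c(C=O)c2c1C[C@H](c1ccc(O)c(CC=C(C)C)c1O)CO2 | target

Total step count: 13.
Longest linear sequence: 11 steps, from resorcinol 1 to target 26 (steps 1, 2, 3, 5, 6, 8, 9, 10, 11, 12, 13).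

Steps most likely to fail

Step 8 (bears the label "Proposed new method:"). Donation from the alkoxy group may slow the electrocyclic opening of the cyclobutenone so much that the ynol ether is lost to hydrolysis or oligomerisation before the ketene reaches it. The ketene may also be consumed by acylating the product phenol. The fallback uses only known reactions: ring A is taken from a preformed phloroglucinol aldehyde and joined to C4 by sp3–sp2 cross-coupling. It sets out from ester 9 and comes back to the route at 25. Saponification of 9 (LiOH, THF/H2O) gives carboxylic acid F1. Coupling with N-hydroxypyridine-2-thione (dicyclohexylcarbodiimide, dark) gives Barton ester F2, and photolysis with iodoform (Barton decarboxylative iodination) gives primary iodide F3. Zinc insertion (Zn dust, LiCl, THF) turns it into alkylzinc iodide F4. The arene partner starts from 2,6-dihydroxy-4-methoxybenzaldehyde F5. Mono-alkylation with 4-methoxybenzyl chloride and K2CO3 gives mono-PMB ether F6, since the remaining chelated hydroxyl should not react. Iodination ortho to that phenol (benzyltrimethylammonium dichloroiodate, NaHCO3) gives aryl iodide F7. Negishi coupling of F4 with F7 (Pd(OAc)2, SPhos, THF, slow addition of an excess of the zinc reagent so that the chelated phenol is tolerated) gives coupled salicylaldehyde F8, in which the C5 oxygen is already methylated. The conditions of step 10 then give diol F9, and the Mitsunobu closure of step 11 gives 25. C3 is never a reacting centre in this sequence.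

Step 6. During warming, the excess of strong bases may metalate ring B, either ortho to a MOM ether or at the benzylic-allylic CH2, where reprotonation can move the prenyl double bond into conjugation. The ynol silyl ether may also hydrolyse during purification. The fallback reaches the same ynolate under much less basic conditions, by oxidation of an acetylide instead of rearrangement of a carbenoid. It sets out from ester 9 and comes back to the route at 12. Reduction with i-Bu2AlH (CH2Cl2, −78 °C) gives aldehyde F10. Seyferth–Gilbert homologation with the Ohira–Bestmann reagent (K2CO3, MeOH) gives terminal alkyne F11. Deprotonation with one equivalent of LiN(SiMe3)2 at −78 °C and oxidation of the lithium acetylide with t-BuOOLi gives ynolate 11, which is silylated on oxygen with triisopropylsilyl triflate to give 12.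

Step 13. Protic acid may add a ring B phenol across the prenyl double bond (chroman formation), and the 4-methoxybenzyl cation may benzylate the electron-rich rings. The fallback separates the two deprotections and avoids protic acid. It sets out from 25 and comes back to the route at 26. Oxidative removal of the PMB group with DDQ (CH2Cl2/pH 7 buffer, 0 °C) is done while both ring B oxygens are still capped, so the prenyl group cannot cyclise; this gives C7 phenol F12. The two aryl MOM ethers are then cleaved with trimethylsilyl triflate and 2,2′-bipyridyl (CH2Cl2, 0 °C) followed by water, which gives 26.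

Further compounds
F1 | step 8 | (3R)-3-ArB-4-[(tert-butyldimethylsilyl)oxy]butanoic acid | OC(=O)C[C@H](c1ccc(OCOC)c(CC=C(C)C)c1OCOC)CO[Si](C)(C)C(C)(C)C
F2 | step 8 | 2-thioxopyridin-1(2H)-yl (3R)-3-ArB-4-[(tert-butyldimethylsilyl)oxy]butanoate (Barton ester) | S=C1C=CC=CN1OC(=O)C[C@H](c1ccc(OCOC)c(CC=C(C)C)c1OCOC)CO[Si](C)(C)C(C)(C)C
F3 | step 8 | tert-butyl{[(2R)-2-ArB-3-iodopropyl]oxy}dimethylsilane | IC[C@H](c1ccc(OCOC)c(CC=C(C)C)c1OCOC)CO[Si](C)(C)C(C)(C)C
F4 | step 8 | {(2R)-2-ArB-3-[(tert-butyldimethylsilyl)oxy]propyl}zinc iodide | I[Zn]C[C@H](c1ccc(OCOC)c(CC=C(C)C)c1OCOC)CO[Si](C)(C)C(C)(C)C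
F5 | step 8 | 2,6-dihydroxy-4-methoxybenzaldehyde | COc1cc(O)c(C=O)c(O)c1
F6 | step 8 | 2-hydroxy-4-methoxy-6-[(4-methoxybenzyl)oxy]benzaldehyde | COc1cc(O)c(C=O)c(OCc2ccc(OC)cc2)c1
F7 | step 8 | 2-hydroxy-3-iodo-4-methoxy-6-[(4-methoxybenzyl)oxy]benzaldehyde | COc1cc(OCc2ccc(OC)cc2)c(C=O)c(O)c1I
F8 | step 8 | 3-{(2R)-2-ArB-3-[(tert-butyldimethylsilyl)oxy]propyl}-2-hydroxy-4-methoxy-6-[(4-methoxybenzyl)oxy]benzaldehyde | COc1cc(OCc2ccc(OC)cc2)c(C=O)c(O)c1C[C@H](c1ccc(OCOC)c(CC=C(C)C)c1OCOC)CO[Si](C)(C)C(C)(C)C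
F9 | step 8 | 3-[(2R)-2-ArB-3-hydroxypropyl]-2-hydroxy-4-methoxy-6-[(4-methoxybenzyl)oxy]benzaldehyde | COc1cc(OCc2ccc(OC)cc2)c(C=O)c(O)c1C[C@H](c1ccc(OCOC)c(CC=C(C)C)c1OCOC)CO
F10 | step 6 | (3R)-3-ArB-4-[(tert-butyldimethylsilyl)oxy]butanal | O=CC[C@H](c1ccc(OCOC)c(CC=C(C)C)c1OCOC)CO[Si](C)(C)C(C)(C)C
F11 | step 6 | tert-butyl{[(2R)-2-ArB-pent-4-yn-1-yl]oxy}dimethylsilane | C#CC[C@H](c1ccc(OCOC)c(CC=C(C)C)c1OCOC)CO[Si](C)(C)C(C)(C)C
F12 | step 13 | (3R)-3-ArB-7-hydroxy-5-methoxy-3,4-dihydro-2H-chromene-8-carbaldehyde | COc1cc(O)c(C=O)c2c1C[C@H](c1ccc(OCOC)c(CC=C(C)C)c1OCOC)CO2
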